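**Retrosynthetic overview**
1. Ring A is closed last: the C1=C10 enone comes from an intramolecular aldol addition of a C2 methyl ketone onto the C10 ketone, then dehydration; the acetate is put on at the very end.
2. Quaternary C4 and the C5–H centre come from a cis-fused γ-lactone (C18–O–C10) alkylated twice on its convex face (methallyl, then methyl); the lactone comes from a 5-exo radical cyclisation of a bromoacetal hung on the C10 allylic alcohol.
3. C13 comes from Ru-BINAP hydrogenation of an E-allylic alcohol, itself from olefination of a side-chain methyl ketone.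
4. Key disconnection C9–C11: intermolecular asymmetric Michael addition of the chiral ketimine of (3R)-2,3-dimethylcyclohexanone to but-3-en-2-one, creating quaternary C9.
5. Ring order: ring B (from (R)-pulegone) first, then the temporary lactone ring, then ring A.

Assumption: atoms are referred to by halimane numbering (ester carbon = C18; side chain C11–C16); α/β refer to the usual drawing with ring A on the left; acetal carbons and centres that are erased later are carried as epimer mixtures.

**Step 1**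
Reactants: 1 (R)-(+)-pulegone
Product: 2 (5R,6S)-5,6-dimethyl-2-(propan-2-ylidene)cyclohexan-1-one
Conditions: LiN(i-Pr)2, THF, −78 °C; then MeI, −78 to 0 °C
Reagents that add atoms: iodomethane, CI
Why: Kinetic deprotonation of the enone at the alpha-prime CH2 followed by SN2 enolate methylation installs the future C20 methyl next to the pulegone stereocentre (future C8), the new centre being inconsequential because it is erased in steps 3 and 4.

**Step 2**
Reactants: 2 (5R,6S)-5,6-dimethyl-2-(propan-2-ylidene)cyclohexan-1-one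
Product: 3 (2S,3R)-2,3-dimethylcyclohexan-1-one
Conditions: 6 M aq. HCl, reflux, acetone distilled off
Reagents that add atoms: none
Why: Acid-catalysed hydration and retro-aldol cleavage of the isopropylidene enone expels acetone while the non-enolisable C3 methyl centre (future C8, R) is untouched.

**Step 3**
Reactants: 3 (2S,3R)-2,3-dimethylcyclohexan-1-one
Product: 4 (1S)-N-[(3R)-2,3-dimethylcyclohexylidene]-1-phenylethan-1-amine
Conditions: (S)-1-phenylethylamine, TsOH (cat.), toluene, reflux, Dean–Stark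
Reagents that add atoms: (S)-1-phenylethylamine, C[C@H](N)c1ccccc1
Why: Acid-catalysed imine condensation with azeotropic water removal gives the ketimine, which equilibrates with its more substituted secondary enamine, the nucleophile of the next step.

**Step 4**
Reactants: 4 (1S)-N-[(3R)-2,3-dimethylcyclohexylidene]-1-phenylethan-1-amine; 5 but-3-en-2-one
Product: 7 (2S,3R)-2,3-dimethyl-2-(3-oxobutyl)cyclohexan-1-one, via Michael adduct imine 6 (not isolated)
Conditions: THF, 25–40 °C, 3 d; then 20% aq. AcOH, 25 °C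
Reagents that add atoms: water, O
Why: This asymmetric Michael addition of a chiral imine (aza-ene-like transfer from the tetrasubstituted secondary enamine) alkylates the more substituted α-carbon anti to the pseudoaxial C8 methyl, on the face also favoured by the (S)-auxiliary, so quaternary C9 forms with the side chain trans to the C8 methyl, and mild acid hydrolysis frees the diketone without aldol cyclisation.

**Step 5**
Reactants: 7 (2S,3R)-2,3-dimethyl-2-(3-oxobutyl)cyclohexan-1-one
Product: 8 ethyl (2E)-5-[(1S,2R)-1,2-dimethyl-6-oxocyclohexyl]-3-methylpent-2-enoate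
Conditions: (EtO)2P(O)CH2CO2Et, NaH, THF, 0 to 25 °C
Reagents that add atoms: triethyl phosphonoacetate, CCOC(=O)CP(=O)(OCC)OCC
Why: Horner–Wadsworth–Emmons olefination is chemoselective for the unhindered methyl ketone over the neopentyl ring ketone and gives mainly the E-enoate (expected about 5:1, Z isomer removed by chromatography), whose geometry later dictates C13.

**Step 6**
Reactants: 8 ethyl (2E)-5-[(1S,2R)-1,2-dimethyl-6-oxocyclohexyl]-3-methylpent-2-enoate
Product: 10 ethyl (2E)-5-[(1S,6R)-1,6-dimethyl-2-oxocyclohex-3-en-1-yl]-3-methylpent-2-enoate, via silyl enol ether 9 (not isolated)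
Conditions: Me3SiOTf, Et3N, CH2Cl2, 0 °C; then Pd(OAc)2 (1.05 equiv), MeCN, 25 °C
Reagents that add atoms: none
Why: Soft enolisation can only occur toward C5 because C9 is quaternary, and Saegusa–Ito oxidation (β-hydride elimination from the divalent palladium enolate) gives the C5=C6 enone.

**Step 7**
Reactants: 10 ethyl (2E)-5-[(1S,6R)-1,6-dimethyl-2-oxocyclohex-3-en-1-yl]-3-methylpent-2-enoate
Product: 11 ethyl (2E)-5-[(1S,2S,6R)-2-hydroxy-1,6-dimethylcyclohex-3-en-1-yl]-3-methylpent-2-enoate
Conditions: NaBH4, CeCl3·7H2O, MeOH, −78 °C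
Reagents that add atoms: none
Why: In this Luche 1,2-reduction hydride should add to the carbonyl face anti to the pseudoaxial C9 methyl, giving the pseudoequatorial α-alcohol at C10 (OH cis to both methyls), the centre that relays configuration to C5.

**Step 8**
Reactants: 11 ethyl (2E)-5-[(1S,2S,6R)-2-hydroxy-1,6-dimethylcyclohex-3-en-1-yl]-3-methylpent-2-enoate
Product: 12 bromoacetal enoate (2-bromo-1-ethoxyethyl ether of 11)
Conditions: ethyl vinyl ether, N-bromosuccinimide, CH2Cl2, −40 to 0 °C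
Reagents that add atoms: ethyl vinyl ether, C=COCC; N-bromosuccinimide, O=C1CCC(=O)N1Br
Why: Bromoetherification of the electron-rich vinyl ether (bromonium ion opened by the allylic alcohol) gives the Ueno–Stork bromoacetal as an inconsequential epimer mixture at the acetal carbon.

**Step 9**
Reactants: 12 bromoacetal enoate
Product: 13 bromoacetal E-allylic alcohol
Conditions: i-Bu2AlH, CH2Cl2, −78 °C; aq. KNaC4H4O6 work-up
Reagents that add atoms: none
Why: Low-temperature 1,2-reduction of the enoate by the aluminium hydride gives the E-allylic alcohol without touching the acetal, the primary bromide or the ring alkene.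

**Step 10**
Reactants: 13 bromoacetal E-allylic alcohol
Product: 14 bromoacetal (3R)-alcohol
Conditions: H2 (100 atm), Ru(OAc)2[(S)-BINAP] (1 mol %), EtOH, 25 °C
Reagents that add atoms: none
Why: Noyori asymmetric hydrogenation of a geraniol-type E-allylic alcohol, directed by hydroxyl coordination to ruthenium, gives with the (S)-BINAP catalyst the (R)-citronellol-type centre (C13 R) and leaves the non-allylic ring alkene and the C–Br bond alone.

**Step 11**
Reactants: 14 bromoacetal (3R)-alcohol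
Product: 15 bromoacetal silyl ether
Conditions: t-BuPh2SiCl, imidazole, DMF, 25 °C
Reagents that add atoms: tert-butyl(chloro)diphenylsilane, CC(C)(C)[Si](Cl)(c1ccccc1)c1ccccc1
Why: Silylation of the primary alcohol gives an ether that survives the radical, enolate, hydride and oxidation steps that follow.

**Step 12**
Reactants: 15 bromoacetal silyl ether
Product: 16 cis-fused bicyclic ethyl acetal
Conditions: Bu3SnH, AIBN (cat.), benzene, 80 °C, slow addition
Reagents that add atoms: none
Why: In this Ueno–Stork 5-exo-trig radical cyclisation the tether from the α-oxygen on C10 can only reach the α face of C5, so the cis-fused ring forms and C5 is fixed (H β), the C6 radical then being reduced by the tin hydride.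

**Step 13**
Reactants: 16 cis-fused bicyclic ethyl acetal
Product: 17 cis-fused γ-lactone
Conditions: m-CPBA, BF3·OEt2, CH2Cl2, 0 to 25 °C
Reagents that add atoms: 3-chloroperoxybenzoic acid, OOC(=O)c1cccc(Cl)c1
Why: Lewis-acid-promoted peracid oxidation of the cyclic acetal (oxocarbenium ion, peroxy acetal, loss of ethanol) converts both acetal epimers into the single lactone.

**Step 14**
Reactants: 17 cis-fused γ-lactone
Product: 18 3-methallyl lactone
Conditions: LiN(i-Pr)2, THF, −78 °C; then CH2=C(CH3)CH2Br, −78 to −20 °C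
Reagents that add atoms: 3-bromo-2-methylprop-1-ene, C=C(C)CBr
Why: Lactone enolate alkylation with a reactive allylic bromide occurs on the convex face, and the new centre is temporary because it is re-enolised in the next step.

**Step 15**
Reactants: 18 3-methallyl lactone
Product: 19 3-methyl-3-methallyl lactone
Conditions: LiN(i-Pr)2, THF, −78 °C; then MeI, −78 to 0 °C
Reagents that add atoms: iodomethane, CI
Why: In this second enolate alkylation iodomethane attacks the convex face anti to C6 of the fused ring, so methyl ends cis to H5 and methallyl is pushed to the concave face, which sets quaternary C4 in the target configuration.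

**Step 16**
Reactants: 19 3-methyl-3-methallyl lactone
Product: 20 diol
Conditions: LiAlH4, THF, 0 °C
Reagents that add atoms: none
Why: Hydride reduction of the lactone gives the 1,4-diol, unmasking the C18 carbinol and the C10 alcohol without affecting the alkene or the silyl ether.

**Step 17**
Reactants: 20 diol
Product: 21 keto aldehyde
Conditions: (COCl)2, DMSO, CH2Cl2, −78 °C; then Et3N, −78 to 0 °C
Reagents that add atoms: none
Why: Swern oxidation converts both alcohols at low temperature, activating both hydroxyls before base is added so that no lactol forms and the hindered C5–H is not epimerised.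

**Step 18**
Reactants: 21 keto aldehyde
Product: 22 keto acid
Conditions: NaClO2, NaH2PO4, 2-methylbut-2-ene, t-BuOH/H2O, 25 °C
Reagents that add atoms: sodium chlorite, [Na+].[O-]Cl=O
Why: Pinnick oxidation is selective for the neopentyl aldehyde, the alkene scavenger removing HOCl so that the methallyl group and the ketone are untouched.

**Step 19**
Reactants: 22 keto acid
Product: 23 keto methyl ester
Conditions: Me3SiCHN2, toluene/MeOH, 25 °C
Reagents that add atoms: (trimethylsilyl)diazomethane, C[Si](C)(C)C=[N+]=[N-]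
Why: Neutral O-methylation of the hindered carboxylic acid by the diazoalkane installs the C18 methyl ester without base.

**Step 20**
Reactants: 23 keto methyl ester
Product: 25 diketo ester, via secondary ozonide 24 (not isolated)
Conditions: O3, CH2Cl2, −78 °C; then Me2S, −78 to 25 °C
Reagents that add atoms: ozone, [O-][O+]=O
Why: Ozonolysis of the 1,1-disubstituted alkene with reductive work-up reveals the methyl ketone (C2 carbonyl, C1 methyl) of the 1,5-diketone.

**Step 21**
Reactants: 25 diketo ester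
Product: 26 ketol
Conditions: LiN(SiMe3)2, THF, −78 to −20 °C; AcOH quench at −78 °C
Reagents that add atoms: none
Why: Kinetic deprotonation of the methyl ketone CH3 and six-membered intramolecular aldol addition to the C10 ketone closes ring A under conditions that do not enolise the hindered C5–H.

**Step 22**
Reactants: 26 ketol
Product: 28 silyl-protected enone, via ketol trifluoroacetate 27 (not isolated)
Conditions: (CF3CO)2O, DBU, CH2Cl2, 0 to 25 °C
Reagents that add atoms: none
Why: Acylation of the tertiary alcohol and E1cB elimination through the C2 enolate gives the conjugated C1=C10 enone without touching H5.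

**Step 23**
Reactants: 28 silyl-protected enone
Product: 29 hydroxy enone
Conditions: HF·pyridine, THF/pyridine, 0 to 25 °C
Reagents that add atoms: none
Why: Fluoride-driven desilylation under mildly acidic conditions frees the C15 alcohol and avoids base that could epimerise the γ-position C5.

**Step 24**
Reactants: 29 hydroxy enone
Product: 30 methyl (1S,5S,6R,8aS)-5-[(3R)-5-acetoxy-3-methylpentyl]-1,5,6-trimethyl-3-oxo-1,2,3,5,6,7,8,8a-octahydronaphthalene-1-carboxylate
Conditions: Ac2O, pyridine, DMAP (cat.), CH2Cl2, 25 °C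
Reagents that add atoms: acetic anhydride, CC(=O)OC(C)=O
Why: Nucleophile-catalysed acetylation of the primary alcohol completes the target.

**Compound list**
1 | (R)-(+)-pulegone, (5R)-5-methyl-2-(propan-2-ylidene)cyclohexan-1-one | C[C@@H]1CCC(=C(C)C)C(=O)C1 | starting material
2 | (5R,6S)-5,6-dimethyl-2-(propan-2-ylidene)cyclohexan-1-one (trans; minor cis C6 epimer carried along) | C[C@@H]1CCC(=C(C)C)C(=O)[C@H]1C | intermediate
3 | (2S,3R)-2,3-dimethylcyclohexan-1-one (trans major; C2 epimerisable) | C[C@@H]1CCCC(=O)[C@H]1C | intermediate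
4 | (1S)-N-[(3R)-2,3-dimethylcyclohexylidene]-1-phenylethan-1-amine (C2 epimers, C=N isomers) | C[C@@H]1CCCC(=N[C@@H](C)c2ccccc2)C1C | intermediate
5 | but-3-en-2-one (methyl vinyl ketone) | CC(=O)C=C | starting material
6 | 4-[(1S,2R)-1,2-dimethyl-6-{[(1S)-1-phenylethyl]imino}cyclohexyl]butan-2-one | C[C@@H]1CCCC(=N[C@@H](C)c2ccccc2)[C@@]1(C)CCC(C)=O | intermediate
7 | (2S,3R)-2,3-dimethyl-2-(3-oxobutyl)cyclohexan-1-one | O=C1CCC[C@@H](C)[C@]1(C)CCC(C)=O | intermediate
8 | ethyl (2E)-5-[(1S,2R)-1,2-dimethyl-6-oxocyclohexyl]-3-methylpent-2-enoate | O=C1CCC[C@@H](C)[C@]1(C)CC/C(C)=C/C(=O)OCC | intermediate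
9 | ethyl (2E)-5-[(1S,6R)-1,6-dimethyl-2-(trimethylsilyloxy)cyclohex-2-en-1-yl]-3-methylpent-2-enoate | C[Si](C)(C)OC1=CCC[C@@H](C)[C@]1(C)CC/C(C)=C/C(=O)OCC | intermediate
10 | ethyl (2E)-5-[(1S,6R)-1,6-dimethyl-2-oxocyclohex-3-en-1-yl]-3-methylpent-2-enoate | O=C1C=CC[C@@H](C)[C@]1(C)CC/C(C)=C/C(=O)OCC | intermediate
11 | ethyl (2E)-5-[(1S,2S,6R)-2-hydroxy-1,6-dimethylcyclohex-3-en-1-yl]-3-methylpent-2-enoate | O[C@H]1C=CC[C@@H](C)[C@]1(C)CC/C(C)=C/C(=O)OCC | intermediate
12 | ethyl (2E)-5-[(1S,2S,6R)-2-(2-bromo-1-ethoxyethoxy)-1,6-dimethylcyclohex-3-en-1-yl]-3-methylpent-2-enoate (acetal epimers) | CCOC(CBr)O[C@H]1C=CC[C@@H](C)[C@]1(C)CC/C(C)=C/C(=O)OCC | intermediate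
13 | (2E)-5-[(1S,2S,6R)-2-(2-bromo-1-ethoxyethoxy)-1,6-dimethylcyclohex-3-en-1-yl]-3-methylpent-2-en-1-ol | CCOC(CBr)O[C@H]1C=CC[C@@H](C)[C@]1(C)CC/C(C)=C/CO | intermediate
14 | (3R)-5-[(1S,2S,6R)-2-(2-bromo-1-ethoxyethoxy)-1,6-dimethylcyclohex-3-en-1-yl]-3-methylpentan-1-ol | CCOC(CBr)O[C@H]1C=CC[C@@H](C)[C@]1(C)CC[C@@H](C)CCO | intermediate
15 | {[(3R)-5-[(1S,2S,6R)-2-(2-bromo-1-ethoxyethoxy)-1,6-dimethylcyclohex-3-en-1-yl]-3-methylpentyl]oxy}(tert-butyl)diphenylsilane | CCOC(CBr)O[C@H]1C=CC[C@@H](C)[C@]1(C)CC[C@@H](C)CCO[Si](c2ccccc2)(c2ccccc2)C(C)(C)C | intermediate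
16 | (3aR,6R,7S,7aS)-7-[(3R)-5-{[tert-butyl(diphenyl)silyl]oxy}-3-methylpentyl]-2-ethoxy-6,7-dimethyloctahydro-1-benzofuran (C2 epimers) | CCOC1C[C@H]2CC[C@@H](C)[C@](C)(CC[C@@H](C)CCO[Si](c3ccccc3)(c3ccccc3)C(C)(C)C)[C@H]2O1 | intermediate
17 | (3aR,6R,7S,7aS)-7-[(3R)-5-{[tert-butyl(diphenyl)silyl]oxy}-3-methylpentyl]-6,7-dimethylhexahydro-1-benzofuran-2(3H)-one | O=C1C[C@H]2CC[C@@H](C)[C@](C)(CC[C@@H](C)CCO[Si](c3ccccc3)(c3ccccc3)C(C)(C)C)[C@H]2O1 | intermediate
18 | (3R,3aR,6R,7S,7aS)-7-[(3R)-5-{[tert-butyl(diphenyl)silyl]oxy}-3-methylpentyl]-6,7-dimethyl-3-(2-methylprop-2-en-1-yl)hexahydro-1-benzofuran-2(3H)-one | O=C1[C@H](CC(C)=C)[C@H]2CC[C@@H](C)[C@](C)(CC[C@@H](C)CCO[Si](c3ccccc3)(c3ccccc3)C(C)(C)C)[C@H]2O1 | intermediate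
19 | (3S,3aR,6R,7S,7aS)-7-[(3R)-5-{[tert-butyl(diphenyl)silyl]oxy}-3-methylpentyl]-3,6,7-trimethyl-3-(2-methylprop-2-en-1-yl)hexahydro-1-benzofuran-2(3H)-one | O=C1[C@@](C)(CC(C)=C)[C@H]2CC[C@@H](C)[C@](C)(CC[C@@H](C)CCO[Si](c3ccccc3)(c3ccccc3)C(C)(C)C)[C@H]2O1 | intermediate
20 | (1S,2S,3R,6R)-2-[(3R)-5-{[tert-butyl(diphenyl)silyl]oxy}-3-methylpentyl]-6-[(2S)-1-hydroxy-2,4-dimethylpent-4-en-2-yl]-2,3-dimethylcyclohexan-1-ol | OC[C@@](C)(CC(C)=C)[C@H]1CC[C@@H](C)[C@](C)(CC[C@@H](C)CCO[Si](c2ccccc2)(c2ccccc2)C(C)(C)C)[C@H]1O | intermediate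
21 | (2S)-2-[(1R,3S,4R)-3-[(3R)-5-{[tert-butyl(diphenyl)silyl]oxy}-3-methylpentyl]-3,4-dimethyl-2-oxocyclohexyl]-2,4-dimethylpent-4-enal | O=C[C@@](C)(CC(C)=C)[C@H]1CC[C@@H](C)[C@](C)(CC[C@@H](C)CCO[Si](c2ccccc2)(c2ccccc2)C(C)(C)C)C1=O | intermediate
22 | (2S)-2-[(1R,3S,4R)-3-[(3R)-5-{[tert-butyl(diphenyl)silyl]oxy}-3-methylpentyl]-3,4-dimethyl-2-oxocyclohexyl]-2,4-dimethylpent-4-enoic acid | OC(=O)[C@@](C)(CC(C)=C)[C@H]1CC[C@@H](C)[C@](C)(CC[C@@H](C)CCO[Si](c2ccccc2)(c2ccccc2)C(C)(C)C)C1=O | intermediate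
23 | methyl (2S)-2-[(1R,3S,4R)-3-[(3R)-5-{[tert-butyl(diphenyl)silyl]oxy}-3-methylpentyl]-3,4-dimethyl-2-oxocyclohexyl]-2,4-dimethylpent-4-enoate | COC(=O)[C@@](C)(CC(C)=C)[C@H]1CC[C@@H](C)[C@](C)(CC[C@@H](C)CCO[Si](c2ccccc2)(c2ccccc2)C(C)(C)C)C1=O | intermediate
24 | secondary ozonide of 23, methyl (2S)-2-[(1R,3S,4R)-3-[(3R)-5-{[tert-butyl(diphenyl)silyl]oxy}-3-methylpentyl]-3,4-dimethyl-2-oxocyclohexyl]-2-methyl-3-(3-methyl-1,2,4-trioxolan-3-yl)propanoate (trioxolane epimers) | COC(=O)[C@@](C)(CC2(C)OCOO2)[C@H]1CC[C@@H](C)[C@](C)(CC[C@@H](C)CCO[Si](c3ccccc3)(c3ccccc3)C(C)(C)C)C1=O | intermediate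
25 | methyl (2S)-2-[(1R,3S,4R)-3-[(3R)-5-{[tert-butyl(diphenyl)silyl]oxy}-3-methylpentyl]-3,4-dimethyl-2-oxocyclohexyl]-2-methyl-4-oxopentanoate | COC(=O)[C@@](C)(CC(C)=O)[C@H]1CC[C@@H](C)[C@](C)(CC[C@@H](C)CCO[Si](c2ccccc2)(c2ccccc2)C(C)(C)C)C1=O | intermediate
26 | methyl (1S,5S,6R,8aR)-5-[(3R)-5-{[tert-butyl(diphenyl)silyl]oxy}-3-methylpentyl]-4a-hydroxy-1,5,6-trimethyl-3-oxodecahydronaphthalene-1-carboxylate (C4a configuration not assigned, inconsequential) | COC(=O)[C@@]1(C)CC(=O)CC2(O)[C@@H]1CC[C@@H](C)[C@]2(C)CC[C@@H](C)CCO[Si](c3ccccc3)(c3ccccc3)C(C)(C)C | intermediate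
27 | trifluoroacetate ester of ketol 26 at the C4a oxygen | COC(=O)[C@@]1(C)CC(=O)CC2(OC(=O)C(F)(F)F)[C@@H]1CC[C@@H](C)[C@]2(C)CC[C@@H](C)CCO[Si](c3ccccc3)(c3ccccc3)C(C)(C)C | intermediate
28 | methyl (1S,5S,6R,8aS)-5-[(3R)-5-{[tert-butyl(diphenyl)silyl]oxy}-3-methylpentyl]-1,5,6-trimethyl-3-oxo-1,2,3,5,6,7,8,8a-octahydronaphthalene-1-carboxylate | COC(=O)[C@@]1(C)CC(=O)C=C2[C@@H]1CC[C@@H](C)[C@]2(C)CC[C@@H](C)CCO[Si](c3ccccc3)(c3ccccc3)C(C)(C)C | intermediate
29 | methyl (1S,5S,6R,8aS)-5-[(3R)-5-hydroxy-3-methylpentyl]-1,5,6-trimethyl-3-oxo-1,2,3,5,6,7,8,8a-octahydronaphthalene-1-carboxylate | COC(=O)[C@@]1(C)CC(=O)C=C2[C@@H]1CC[C@@H](C)[C@]2(C)CC[C@@H](C)CCO | intermediate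
30 | methyl (1S,5S,6R,8aS)-5-[(3R)-5-acetoxy-3-methylpentyl]-1,5,6-trimethyl-3-oxo-1,2,3,5,6,7,8,8a-octahydronaphthalene-1-carboxylate (CNP0250576.1; halimane numbering 4S,5S,8R,9S,13R) | COC(=O)[C@@]1(C)CC(=O)C=C2[C@@H]1CC[C@@H](C)[C@]2(C)CC[C@@H](C)CCOC(C)=O | target

**Totals and risks**
Total step count: 24. Longest linear sequence: 24 steps (fully linear, 1 to 30).

Most likely to fail, first: the Michael addition of step 4. The ketimine of a 2,3-disubstituted cyclohexanone is more hindered than the usual 2-substituted cases, so the addition may be slow or less selective. The fallback sets out from ketone 3 and comes back at diketone 7. Ketone 3 is converted under equilibrating conditions (Me3SiCl, NaI, Et3N, MeCN) into the more substituted silyl enol ether (R)-[(2,3-dimethylcyclohex-1-en-1-yl)oxy]trimethylsilane F1. A Mukaiyama–Michael addition of F1 to but-3-en-2-one 5 (TiCl4, CH2Cl2, −78 °C, aqueous work-up) then gives 7, the trans selectivity now resting only on the C8 methyl.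

Second: the reduction of step 7, whose facial selectivity at C10 decides the configuration later relayed to C5. The fallback sets out from enone 10 and comes back at alcohol 11. If hydride delivers mainly the epimer ethyl (2E)-5-[(1S,2R,6R)-2-hydroxy-1,6-dimethylcyclohex-3-en-1-yl]-3-methylpent-2-enoate F2, this is inverted by Mitsunobu esterification (4-nitrobenzoic acid, PPh3, diisopropyl azodicarboxylate, toluene) to the 4-nitrobenzoate ester of 11 F3. Ethanolysis of F3 (K2CO3, EtOH) then gives 11.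

Third: the ring closure of step 21, where a lithium enolate must add to a very hindered ketone and may instead revert or attack the ester. The fallback sets out from diketo ester 25 and comes back at ketol 26. The kinetic enolate of the methyl ketone is trapped (LiN(SiMe3)2, Me3SiCl, THF, −78 °C) as the trimethylsilyl enol ether of 25 F4. An intramolecular Mukaiyama aldol addition (TiCl4, CH2Cl2, −78 °C), in which the Lewis acid activates the C10 ketone under non-basic conditions, then gives 26.

**Further compounds**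
F1 | step 4 | (R)-[(2,3-dimethylcyclohex-1-en-1-yl)oxy]trimethylsilane | C[C@@H]1CCCC(O[Si](C)(C)C)=C1C
F2 | step 7 | ethyl (2E)-5-[(1S,2R,6R)-2-hydroxy-1,6-dimethylcyclohex-3-en-1-yl]-3-methylpent-2-enoate | O[C@@H]1C=CC[C@@H](C)[C@]1(C)CC/C(C)=C/C(=O)OCC
F3 | step 7 | (1S,5R,6S)-6-[(3E)-5-ethoxy-3-methyl-5-oxopent-3-en-1-yl]-5,6-dimethylcyclohex-2-en-1-yl 4-nitrobenzoate | O=C(O[C@H]1C=CC[C@@H](C)[C@]1(C)CC/C(C)=C/C(=O)OCC)c1ccc(cc1)[N+](=O)[O-]
F4 | step 21 | methyl (2S)-2-[(1R,3S,4R)-3-[(3R)-5-{[tert-butyl(diphenyl)silyl]oxy}-3-methylpentyl]-3,4-dimethyl-2-oxocyclohexyl]-2-methyl-4-(trimethylsilyloxy)pent-4-enoate | COC(=O)[C@@](C)(CC(=C)O[Si](C)(C)C)[C@H]1CC[C@@H](C)[C@](C)(CC[C@@H](C)CCO[Si](c2ccccc2)(c2ccccc2)C(C)(C)C)C1=O
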